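**Plan**
1. Retrosynthesis (chroman numbering O1, C2, C3, C4, C4a, C5–C8, C8a): cut the enone C=C (Claisen–Schmidt), then the prenyl C=C (Wittig on a C3 acetaldehyde arm), then the two chroman bonds C4–C4a and C2–C3 together.
2. The feature that allows this: O1 carries the CMe2 carbon C2 and sits on the C8a=C4a edge of the trioxygenated ring A, so ArO+=CMe2 is a latent cationic 2-oxadiene (C2=O1+–C8a=C4a) and C3–C4 is the two-carbon partner; C4a is ortho/para to all three ring oxygens.
3. The partner is an enantiopure 2,3-dihydrofuran: its ring oxygen fixes the regiochemistry (oxygen ends on C4, later reduced to CH2), and its ring carbons become the CH2–CH= of the prenyl group.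
4. Forward order: dihydrofuran (2 steps); ketal of a symmetric 4-hydroxy-2,6-dimethoxyacetophenone; formal [4+2] closing the dihydropyran ring; reductive opening of the helper ring; BCl3 (5-OMe and OBn); glycol cleavage; Wittig; aldol condensation; MOM removal.
5. Stereochemistry: C3 (S) is set in the key step by 1,3-induction from the CH(CH2OBn) centre derived from (R)-benzyl glycidyl ether, which is then excised by periodate; the E-enone comes from the thermodynamic condensation.

Key step: step 4

Remark: 1-(4-hydroxy-2,6-dimethoxyphenyl)ethan-1-one and (R)-benzyl glycidyl ether are taken as purchasable. Any C3-epimeric material stays diastereomeric up to compound 10 and is to be removed before step 7.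

**Step 1**
Reactants: 1 (2R)-2-[(benzyloxy)methyl]oxirane
Product: 2 (2R)-1-(benzyloxy)pent-4-yn-2-ol
Conditions: LiC≡CH·H2NCH2CH2NH2 (1.5 equiv), DMSO, 0 °C → rt; H2O
Reagents that add atoms: lithium acetylide ethylenediamine complex, [Li+].[C-]#C.NCCN
Why: SN2 opening of the terminal epoxide at its CH2 carbon by the acetylide; the stereocenter is not involved and keeps its configuration.

**Step 2**
Reactants: 2 (2R)-1-(benzyloxy)pent-4-yn-2-ol
Product: 3 (2R)-2-[(benzyloxy)methyl]-2,3-dihydrofuran
Conditions: Mo(CO)6 (0.25 equiv), Et3N, Et2O, hν (350 nm), rt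
Reagents that add atoms: none
Why: Endo-selective alkynol cycloisomerization: the terminal alkyne becomes a molybdenum vinylidene whose carbene carbon is attacked by the hydroxyl group, giving the cyclic enol ether without touching the carbinol centre.

**Step 3**
Reactants: 4 1-(4-hydroxy-2,6-dimethoxyphenyl)ethan-1-one
Product: 5 1-{2,6-dimethoxy-4-[(2-methoxypropan-2-yl)oxy]phenyl}ethan-1-one
Conditions: 2-methoxypropene (5 equiv), pyridinium p-toluenesulfonate (2 mol%), CH2Cl2, 0 °C; Et3N, concentrate, use crude
Reagents that add atoms: 2-methoxypropene, COC(C)=C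
Why: Acid-catalysed Markovnikov addition of the only phenolic O–H to the enol ether (mixed-ketal formation, as in 2-methoxyprop-2-yl protection); the labile ketal is carried on without chromatography.

**Step 4**
Reactants: 5 1-{2,6-dimethoxy-4-[(2-methoxypropan-2-yl)oxy]phenyl}ethan-1-one; 3 (2R)-2-[(benzyloxy)methyl]-2,3-dihydrofuran
Product: 8 1-[(2R,3aS,9bR)-2-[(benzyloxy)methyl]-7,9-dimethoxy-4,4-dimethyl-2,3,3a,9b-tetrahydro-4H-furo[3,2-c]chromen-8-yl]ethan-1-one, via O-aryl oxocarbenium triflate 6 (not isolated), via oxolanylium triflate 7 (not isolated)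
Conditions: Me3SiOTf (1.1 equiv), 2,6-di-tert-butyl-4-methylpyridine (1.2 equiv), 4 Å MS, CH2Cl2, −78 °C; slow addition of 3 (1.0 equiv) to 5 (1.5 equiv), −78 → −40 °C; aq. NaHCO3
Reagents that add atoms: none
Why: Proposed new method: Me3SiOTf silylates the more basic methoxy oxygen of 5 and expels Me3SiOMe, leaving the O-aryl oxocarbenium ion 6 (a cationic 2-oxadiene: C=O+ plus the adjacent aromatic C=C); the nucleophilic enol-ether carbon C4 of 3 adds to its carbenium carbon to give the cyclic oxocarbenium ion 7 (bond C3a–C4), and the arene carbon ortho to the ether oxygen then attacks C5 of that ion (bond C9b–C9a), an overall stepwise formal [4+2]. The closest known reaction types are the oxa-Povarov reaction of aldehyde-derived O-aryl oxocarbenium ions with alkenes, the Lewis-acid addition of acetone ketals to enol ethers (Müller-Cunradi–Pieroh reaction) and the Povarov reaction of N-aryl iminium ions with 2,3-dihydrofuran; the union of a ketone-derived O-aryl oxocarbenium ion with a cyclic enol ether is the untested part. The dihydropyran ring closes by a 6-exo-trig Friedel–Crafts attack on the ring C=O+ of 7, which for geometric reasons gives the cis ring fusion. The stereocenter C3a (C3 of the target) is set in the first bond formation, in which the bulky tertiary cation approaches the dihydrofuran face anti to the benzyloxymethyl group at C2 (1,3-induction, as in electrophilic additions to 5-O-protected 2,3-dideoxy furanoid glycals); C9b follows from the cis fusion and is erased in step 5. The step needs cross-selectivity between two enol-ether-type partners and a single site of arylation: 6 is the least stabilised, most electrophilic cation present and 3 the best π-nucleophile, 3 is added slowly to an excess of 5 with a hindered pyridine buffering the triflic acid, and the two positions ortho to the ether oxygen of ring A are equivalent by symmetry and activated by three ortho/para oxygens.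

**Step 5**
Reactants: 8 1-[(2R,3aS,9bR)-2-[(benzyloxy)methyl]-7,9-dimethoxy-4,4-dimethyl-2,3,3a,9b-tetrahydro-4H-furo[3,2-c]chromen-8-yl]ethan-1-one
Product: 9 1-[(3R)-3-[(2R)-3-(benzyloxy)-2-hydroxypropyl]-5,7-dimethoxy-2,2-dimethyl-3,4-dihydro-2H-chromen-6-yl]ethan-1-one
Conditions: Et3SiH (5 equiv), BF3·OEt2 (2 equiv), CH2Cl2, −78 → −30 °C; aq. NaHCO3
Reagents that add atoms: none
Why: Ionic hydrogenation: BF3 ionises only the benzylic C9b–O bond (cation stabilised by two ortho and one para oxygen) and excess silane delivers hydride before proton loss can occur, while the non-benzylic chroman ether, the benzyl ether and the twisted di-ortho-substituted ketone should not react at this temperature; C3 is untouched (its descriptor changes to R only through substituent priorities).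

**Step 6**
Reactants: 9 1-[(3R)-3-[(2R)-3-(benzyloxy)-2-hydroxypropyl]-5,7-dimethoxy-2,2-dimethyl-3,4-dihydro-2H-chromen-6-yl]ethan-1-one
Product: 10 1-[(3R)-3-[(2R)-2,3-dihydroxypropyl]-5-hydroxy-7-methoxy-2,2-dimethyl-3,4-dihydro-2H-chromen-6-yl]ethan-1-one
Conditions: BCl3 (5 equiv), pentamethylbenzene (3 equiv), CH2Cl2, −78 → 0 °C; MeOH, then aq. NaHCO3
Reagents that add atoms: none
Why: Chelation-directed demethylation ortho to the ketone, in which BCl3 is expected to cleave the 5-OMe (flanked by acetyl and C4a, twisted out of plane and more basic) in preference to the 7-OMe, the boron chelate then stopping at the mono-phenol; the benzyl ether is cleaved in the same operation with pentamethylbenzene trapping the benzyl cation.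

**Step 7**
Reactants: 10 1-[(3R)-3-[(2R)-2,3-dihydroxypropyl]-5-hydroxy-7-methoxy-2,2-dimethyl-3,4-dihydro-2H-chromen-6-yl]ethan-1-one
Product: 11 2-[(3R)-6-acetyl-5-hydroxy-7-methoxy-2,2-dimethyl-3,4-dihydro-2H-chromen-3-yl]acetaldehyde
Conditions: NaIO4 (1.5 equiv), THF/pH 7 buffer, 0 °C → rt
Reagents that add atoms: none
Why: Malaprade glycol cleavage removes the terminal carbon and the auxiliary stereocenter and leaves the two-carbon aldehyde arm; the chelated ortho-acyl phenol is a poor substrate for periodate oxidation.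

**Step 8**
Reactants: 11 2-[(3R)-6-acetyl-5-hydroxy-7-methoxy-2,2-dimethyl-3,4-dihydro-2H-chromen-3-yl]acetaldehyde
Product: 12 1-[(3S)-5-hydroxy-7-methoxy-2,2-dimethyl-3-(3-methylbut-2-en-1-yl)-3,4-dihydro-2H-chromen-6-yl]ethan-1-one
Conditions: isopropyltriphenylphosphonium iodide (3.0 equiv), n-butyllithium (2.9 equiv), THF, 0 °C; add 11 at −78 °C → rt
Reagents that add atoms: isopropyltriphenylphosphonium iodide, CC(C)[P+](c1ccccc1)(c1ccccc1)c1ccccc1.[I-]
Why: Wittig olefination with the non-stabilised isopropylidene ylide is selective for the aldehyde, because the hindered aryl ketone is present as its unreactive phenoxide (one equivalent of ylide is spent on the phenol); the alkene terminus is symmetric, so no geometry issue arises.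

**Step 9**
Reactants: 13 2,4-dihydroxybenzaldehyde
Product: 14 2,4-bis(methoxymethoxy)benzaldehyde
Conditions: NaH (2.4 equiv), MOMCl (2.5 equiv), DMF, 0 °C → rt
Reagents that add atoms: chloromethyl methyl ether, COCCl
Why: Williamson-type O-alkylation of both phenoxides; the strong base is used so that the hydrogen-bonded 2-OH is also protected.

**Step 10**
Reactants: 12 1-[(3S)-5-hydroxy-7-methoxy-2,2-dimethyl-3-(3-methylbut-2-en-1-yl)-3,4-dihydro-2H-chromen-6-yl]ethan-1-one; 14 2,4-bis(methoxymethoxy)benzaldehyde
Product: 15 (2E)-3-[2,4-bis(methoxymethoxy)phenyl]-1-[(3S)-5-hydroxy-7-methoxy-2,2-dimethyl-3-(3-methylbut-2-en-1-yl)-3,4-dihydro-2H-chromen-6-yl]prop-2-en-1-one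
Conditions: KOH (50% aq.), EtOH, rt, argon, dark
Reagents that add atoms: none
Why: Claisen–Schmidt condensation of the methyl ketone enolate with the non-enolisable aldehyde; E1cB dehydration gives the E-enone, and the base-stable MOM ethers keep the aldehyde electrophilic.

**Step 11**
Reactants: 15 (2E)-3-[2,4-bis(methoxymethoxy)phenyl]-1-[(3S)-5-hydroxy-7-methoxy-2,2-dimethyl-3-(3-methylbut-2-en-1-yl)-3,4-dihydro-2H-chromen-6-yl]prop-2-en-1-one
Product: 16 (2E)-3-(2,4-dihydroxyphenyl)-1-[(3S)-5-hydroxy-7-methoxy-2,2-dimethyl-3-(3-methylbut-2-en-1-yl)-3,4-dihydro-2H-chromen-6-yl]prop-2-en-1-one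
Conditions: HCl (3 M aq.)/MeOH 1:10, rt, dark
Reagents that add atoms: none
Why: Acid-catalysed cleavage of the two aryl MOM acetals under mild conditions that the trisubstituted prenyl alkene, the chroman and the hydrogen-bonded 2'-hydroxychalcone should tolerate.

**Compound list**
1 | (2R)-2-[(benzyloxy)methyl]oxirane ((R)-benzyl glycidyl ether) | c1ccccc1COC[C@H]1CO1 | starting material
2 | (2R)-1-(benzyloxy)pent-4-yn-2-ol | c1ccccc1COC[C@H](O)CC#C | intermediate
3 | (2R)-2-[(benzyloxy)methyl]-2,3-dihydrofuran | c1ccccc1COC[C@H]1CC=CO1 | intermediate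
4 | 1-(4-hydroxy-2,6-dimethoxyphenyl)ethan-1-one | CC(=O)c1c(OC)cc(O)cc1OC | starting material
5 | 1-{2,6-dimethoxy-4-[(2-methoxypropan-2-yl)oxy]phenyl}ethan-1-one | CC(=O)c1c(OC)cc(OC(C)(C)OC)cc1OC | intermediate
6 | (4-acetyl-3,5-dimethoxyphenyl)(propan-2-ylidene)oxonium triflate (O-aryl oxocarbenium ion) | CC(=O)c1c(OC)cc(cc1OC)[O+]=C(C)C.[O-]S(=O)(=O)C(F)(F)F | intermediate
7 | 3-[2-(4-acetyl-3,5-dimethoxyphenoxy)propan-2-yl]-5-[(benzyloxy)methyl]oxolan-2-ylium triflate, substituents at C3 and C5 trans (cyclic oxocarbenium ion) | CC(=O)c1c(OC)cc(cc1OC)OC(C)(C)[C@H]1C[C@H](COCc2ccccc2)[O+]=C1.[O-]S(=O)(=O)C(F)(F)F | intermediate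
8 | 1-[(2R,3aS,9bR)-2-[(benzyloxy)methyl]-7,9-dimethoxy-4,4-dimethyl-2,3,3a,9b-tetrahydro-4H-furo[3,2-c]chromen-8-yl]ethan-1-one | CC(=O)c1c(OC)cc2OC(C)(C)[C@H]3C[C@H](COCc4ccccc4)O[C@H]3c2c1OC | intermediate
9 | 1-[(3R)-3-[(2R)-3-(benzyloxy)-2-hydroxypropyl]-5,7-dimethoxy-2,2-dimethyl-3,4-dihydro-2H-chromen-6-yl]ethan-1-one | CC(=O)c1c(OC)cc2OC(C)(C)[C@@H](C[C@@H](O)COCc3ccccc3)Cc2c1OC | intermediate
10 | 1-[(3R)-3-[(2R)-2,3-dihydroxypropyl]-5-hydroxy-7-methoxy-2,2-dimethyl-3,4-dihydro-2H-chromen-6-yl]ethan-1-one | CC(=O)c1c(OC)cc2OC(C)(C)[C@@H](C[C@@H](O)CO)Cc2c1O | intermediate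
11 | 2-[(3R)-6-acetyl-5-hydroxy-7-methoxy-2,2-dimethyl-3,4-dihydro-2H-chromen-3-yl]acetaldehyde | CC(=O)c1c(OC)cc2OC(C)(C)[C@@H](CC=O)Cc2c1O | intermediate
12 | 1-[(3S)-5-hydroxy-7-methoxy-2,2-dimethyl-3-(3-methylbut-2-en-1-yl)-3,4-dihydro-2H-chromen-6-yl]ethan-1-one | CC(=O)c1c(OC)cc2OC(C)(C)[C@@H](CC=C(C)C)Cc2c1O | intermediate
13 | 2,4-dihydroxybenzaldehyde | O=Cc1ccc(O)cc1O | starting material
14 | 2,4-bis(methoxymethoxy)benzaldehyde | O=Cc1ccc(OCOC)cc1OCOC | intermediate
15 | (2E)-3-[2,4-bis(methoxymethoxy)phenyl]-1-[(3S)-5-hydroxy-7-methoxy-2,2-dimethyl-3-(3-methylbut-2-en-1-yl)-3,4-dihydro-2H-chromen-6-yl]prop-2-en-1-one | COc1cc2c(c(O)c1C(=O)/C=C/c1ccc(OCOC)cc1OCOC)C[C@H](CC=C(C)C)C(C)(C)O2 | intermediate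
16 | (2E)-3-(2,4-dihydroxyphenyl)-1-[(3S)-5-hydroxy-7-methoxy-2,2-dimethyl-3-(3-methylbut-2-en-1-yl)-3,4-dihydro-2H-chromen-6-yl]prop-2-en-1-one | COc1cc2c(c(O)c1C(=O)/C=C/c1ccc(O)cc1O)C[C@H](CC=C(C)C)C(C)(C)O2 | target

**Step count**
Total steps: 11. Longest linear sequence: 9 steps (steps 1, 2, 4, 5, 6, 7, 8, 10, 11).

**Steps most likely to fail**

Step 4. The dihydrofuran may oligomerise or the cyclic oxocarbenium ion may lose a proton under the acid, the mixed ketal may ionise on the aryloxy side, or the electrophile may approach syn to the benzyloxymethyl group. The fallback builds the same three bonds stepwise with known reaction types and sets out from 3 and 4. Dihydrofuran 3 is treated with 2,2-dimethoxypropane and catalytic BF3·OEt2 at −78 °C (ketal–enol ether addition, same anti induction), which should give the acetal (3R,5R)-5-[(benzyloxy)methyl]-2-methoxy-3-(2-methoxypropan-2-yl)oxolane F1 as an anomeric mixture. F1 then serves as a furanosyl donor toward phenol 4 (Me3SiOTf, CH2Cl2, −30 °C → rt), where O-arylation followed by the O→C rearrangement of aryl glycosides should place the ring on the carbon ortho to the hydroxyl and give 1-{3-[(3S,5R)-5-[(benzyloxy)methyl]-3-(2-methoxypropan-2-yl)oxolan-2-yl]-4-hydroxy-2,6-dimethoxyphenyl}ethan-1-one F2. Continued exposure to the Lewis acid should ionise the tertiary methyl ether so that the phenol closes the dihydropyran ring, and the reversibly ionising benzylic C–O bond should let the ring fusion settle as cis, so the sequence comes back at 8.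

Step 5. Proton loss from the benzylic cation to a 2H-chromene followed by reprotonation would erode the configuration at C3, and hydride transfer to the ketone could compete. The fallback avoids a free cation and sets out from 8. Hydrogenolysis (H2, Pd(OH)2/C, EtOAc/AcOH) should cleave both benzylic C–O bonds, that of the furan ring and that of the benzyl ether, to give 1-[(3R)-3-[(2R)-2,3-dihydroxypropyl]-5,7-dimethoxy-2,2-dimethyl-3,4-dihydro-2H-chromen-6-yl]ethan-1-one F3. Chelation-directed demethylation of F3 with BCl3 (CH2Cl2, −78 → 0 °C) then comes back at 10.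

Step 6. Discrimination between the 5- and 7-methoxy groups may be insufficient, or the reagent may open the chroman ether. The fallback replaces selective cleavage by exhaustive cleavage and selective re-methylation and sets out from 9. BCl3/n-Bu4NI in excess (CH2Cl2, −78 °C → rt) should remove both methyl ethers and the benzyl ether to give 1-[(3R)-3-[(2R)-2,3-dihydroxypropyl]-5,7-dihydroxy-2,2-dimethyl-3,4-dihydro-2H-chromen-6-yl]ethan-1-one F4. Mono-methylation with MeI (1.05 equiv) and K2CO3 in acetone should then take place at the less hindered 7-OH, the 5-OH being flanked by C4a and held in the hydrogen bond to the ketone, and the sequence comes back at 10.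

**Further compounds**
F1 | step 4 | (3R,5R)-5-[(benzyloxy)methyl]-2-methoxy-3-(2-methoxypropan-2-yl)oxolane | COC(C)(C)[C@H]1C[C@H](COCc2ccccc2)OC1OC
F2 | step 4 | 1-{3-[(3S,5R)-5-[(benzyloxy)methyl]-3-(2-methoxypropan-2-yl)oxolan-2-yl]-4-hydroxy-2,6-dimethoxyphenyl}ethan-1-one | COC(C)(C)[C@H]1C[C@H](COCc2ccccc2)OC1c1c(O)cc(OC)c(C(C)=O)c1OC
F3 | step 5 | 1-[(3R)-3-[(2R)-2,3-dihydroxypropyl]-5,7-dimethoxy-2,2-dimethyl-3,4-dihydro-2H-chromen-6-yl]ethan-1-one | CC(=O)c1c(OC)cc2OC(C)(C)[C@@H](C[C@@H](O)CO)Cc2c1OC
F4 | step 6 | 1-[(3R)-3-[(2R)-2,3-dihydroxypropyl]-5,7-dihydroxy-2,2-dimethyl-3,4-dihydro-2H-chromen-6-yl]ethan-1-one | CC(=O)c1c(O)cc2OC(C)(C)[C@@H](C[C@@H](O)CO)Cc2c1O
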